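The earlier runs and the new flask come from a simulation for an exercise.

At 6.00 min, the last reading of the green run, this flask reads 29.4% electrophile and 61.8% product, and I want its state at 30 min.

- green: electrophile 0.019 M; nucleophile 1.5 equiv; free base 3 equiv; protic impurity 5.7 mM; the very flask that is asked about, followed so far
- flask: electrophile 0.019 M; nucleophile 1.50 equiv; free base 3.00 equiv; protic impurity 5.70 mM; time 30 min

- green (time / min: electrophile / %, product / %): 0.833: 70.4, 27.2; 2.00: 52.4, 44.0; 4.00: 38.0, 55.2; 6.00: 29.4, 61.8

(readings scatter by 0.5 percentage points)

- the analysis behind the earlier runs scatters by 0.5 percentage points, standard deviation
- the earlier runs do not show how much of nucleophile is bound; that part of a forecast is a guess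

- part of the electrophile that has reacted at 30 min
- share of the unused nucleophile that is free and not bound as protonated nucleophile, at 30 min

I build this flask up one process at a time. With the main step alone, electrophile and nucleophile give product, and the nucleophile charge of 1.50 equiv leaves some to spare, so the electrophile ends as product. Now I add the acid that the step sets free: if a second nucleophile takes it up, each product costs two nucleophile. The green readings support this. Product rate over electrophile times free nucleophile, counted two per product, keeps a factor 0.951 of its first value in the last interval. Counted one per product, it keeps 0.381.

So I carry the nucleophile ceiling, the product that the charge pays for at two nucleophile each: 75.0% of the electrophile, which makes the nucleophile the limiting reagent.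

Last comes the side loss. At 6.00 min, 8.80% of the electrophile is neither electrophile nor product, and over the time integral of the electrophile fraction, 3.00 min, that reads as 0.0293 min⁻¹. Taking the product still under the ceiling as made at once, 16.2% electrophile remains for this route, and it falls to 8.02% by 30 min. My own figure for c is therefore 92.0%; the free share I cannot read.

The forecast gives 93% reacted and 12% free, holding that “this acid mostly sits on the nucleophile rather than the base”.

This flask gives 91.8% reacted and 11.2% free, within the forecast's margins.

    electrophile + nucleophile → acid set free + product (k = 0.290 L mol⁻¹ s⁻¹)
    nucleophile + acid set free ⇌ protonated nucleophile, settled at all times (K = 3900 L mol⁻¹)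
    acid set free + free base ⇌ salt of the base, settled at all times (K = 19.0 L mol⁻¹)
    electrophile + protic impurity → quenched substrate (k = 0.0990 L mol⁻¹ s⁻¹)
    2 nucleophile → homo dimer (k = 0.0220 L mol⁻¹ s⁻¹)

At 30.0 min this flask has 76.1% product beside the ceiling of 75.0%, and 8.20% electrophile beside my 8.02%. In this flask, c moves by 5 points at 1.25 equiv nucleophile with the other amounts and the time held, and equally at 18.8 min or 57.3 min with the amounts held. The neighbouring flask with 0.380 equiv nucleophile has a ceiling of 19.0%. It ends with 54.5% reacted and 28.6% product, 9.6 percentage points above that ceiling, with 0.00399 M in acid set free and salt of the base together, against 0.00145 M protonated nucleophile.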